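A small charge of L on a large charge of J makes little Q: Sunday's last two readings average 4.55 %, while Tuesday's, with the same L on less J, average 44.3 %.

| flask | J | L | remark | time |
|---|---|---|---|---|
| Tuesday's | 0.085 M | 0.11 M | run made earlier |  |
| Sunday's | 0.33 M | 0.11 M | run made earlier |  |
| Saturday's | 0.10 M | 0.29 M | run made earlier |  |
| grey | 0.40 M | 0.110 M |  | 50 min |
| teal | 0.40 M | 0.400 M |  | 50 min |
| blue | 0.10 M | 0.400 M |  | 50 min |
| violet | 0.10 M | 0.110 M |  | 50 min |

| run | time / min | Q / % |
|---|---|---|
| Tuesday's | 6.00 | 44.1 |
| Tuesday's | 12.0 | 44.7 |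
| Tuesday's | 20.0 | 44.1 |
| Tuesday's | 25.0 | 44.5 |
| Sunday's | 2.00 | 3.8 |
| Sunday's | 5.00 | 4.2 |
| Sunday's | 10.0 | 4.6 |
| Sunday's | 25.0 | 4.5 |
| Saturday's | 2.00 | 75.5 |
| Saturday's | 5.00 | 58.9 |
| Saturday's | 10.0 | 50.2 |
| Saturday's | 25.0 | 44.3 |

(scatter of a reading: 0.5 percentage points)

* the flasks by amount of Q, in percent of the J charged, highest first, at 50 min (grey / teal / blue / violet)
* the amount of Q, in percent of the J charged of the flask you put first, at 50 min
* the amount of Q, in percent of the J charged of the flask you put last, at 50 min

- the numbers in the tables scatter with a standard deviation of 0.5 percentage points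

*Which number carries over from run to run?* The equivalents e, charged L over charged J. I take it that each Q costs two L. So below e = 2, L is the limiting reagent, and I assume e sets Q there, whatever the size of the charge.

*Does time matter?* Little, late in those runs. Tuesday's reads flat from 6.00 min to 25.0 min, and Sunday's reads 4.6 % and then 4.5 %, so I carry both levels to 50 min.

*How do you join the ends?* Sunday's has e = 0.333 and Tuesday's e = 1.29. I draw a power law through both, Q proportional to e to the power n. The lean slope, the logarithm of the Q ratio over the logarithm of the e ratio, is n = 1.68.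

*And the flasks?* Violet has e = 1.10, so I reckon Q at 33.7 %. Teal has e = 1.00, so 28.7 %. Grey has e = 0.275, so 3.29 %.

*Blue has the most L. Why not put it first?* Saturday's Q reads 75.5 % and falls to 44.3 %, and I read that as Q taking up more L. I assume an equilibrium, with a third L on the rest. Taking Saturday's last reading as the end, and counting Q and that one other form, I read K = 36.7 L mol⁻¹.

*So blue?* Counting three L on each J leaves free L of 0.100 M, and my K then gives Q of 21.4 %. That Q hands back L, and a second pass gives 18.3 %. My order is violet, teal, blue, grey.

The forecast, on its own reckoning, gave violet > teal > blue > grey, top 34 %, low 3.2 %, holding that “Saturday's decay slows too early for an irreversible step”.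

The flasks give violet > teal > blue > grey: violet 33.4 %, teal 28.4 %, blue 20.2 %, grey 2.52 %.

    J + L → D (k = 1.13 L mol⁻¹ s⁻¹)
    L + D → Q (k = 0.815 L mol⁻¹ s⁻¹)
    L + Q ⇌ Z (K = 32.0 L mol⁻¹, k = 0.0297 L mol⁻¹ s⁻¹)
    D → E (k = 0.00192 s⁻¹)

The lean slope 1.68 lands 0.30 points high in violet and 0.77 points high in grey. In grey at 0.0244 min, L has a half-life of 1.8 s by J + L → D, against 6.0 min for D by D → E. At that moment L goes into D at 10 times its rate into Q, and at 50.0 min grey holds E 22.4 % and Q 2.52 %.

Now take grey with 0.19 M of L, so e = 0.475. The lean slope gives Q = 8.24 %, and the computed flask gives 7.15 %.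

All runs come from a simulation from invented constants.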